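The data were computed on assumed constants; scatter was added.

A leftover of undissolved solid substrate may add nothing to the reaction. Each flask here starts with none of it in solution, and the earlier runs can test the idea.

| flask | solid substrate | coupling partner | remark | time |
|---|---|---|---|---|
| south-east | 0.085 M | 0.17 M | run made earlier |  |
| east | 0.13 M | 0.17 M | run made earlier |  |
| north-east | 0.17 M | 0.085 M | run made earlier |  |
| flask | 0.17 M | 0.170 M |  | 80 min |

| run | time / min | single product / % |
|---|---|---|
| south-east | 8.00 | 1 |
| south-east | 25.0 | 9 |
| south-east | 40.0 | 16 |
| south-east | 60.0 | 26 |
| east | 8.00 | 0 |
| east | 25.0 | 3 |
| east | 40.0 | 7 |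
| east | 60.0 | 18 |
| north-east | 8.00 | 0 |
| north-east | 25.0 | 0 |
| north-east | 40.0 | 6 |
| north-east | 60.0 | 8 |

(each reading ± 2 percentage points)

- as a solid, counted per litre of solution: solid substrate
- the numbers in the tables scatter by 2 percentage points (one standard deviation)
- at the start none of the solid substrate is in solution

- equivalents of coupling partner to solid substrate, everything else as given, that leave most single product at 80 min
- the amount of single product then, in percent of the solid substrate charged
- the amount of single product with the amounts as given

We read the last row of each table, at 60.0 min. Our zero is the statistical case: the percentage does not change with the charge, so east should read what south-east reads, 26%. East reads 18%, which is 8 percentage points off, against a scatter of 2 points.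

So we multiply each percentage by its charge. South-east then holds 0.0221 M of single product and east 0.0234 M, close readings. This looks zero order in the charged solid. North-east has the flask's solid charge but half the coupling partner, and it reads lower, 0.0136 M. If the charge adds nothing, this lower reading goes with the coupling partner, so single product rises with the coupling partner, and we keep north-east out of the mean below, which is for 0.170 M.

The mean of south-east and east rises from 0.0114 M at 40.0 min to 0.0227 M at 60.0 min. Carried on in a straight line, it reaches 0.0341 M at 80 min. We call this the output: single product per litre at that time with 0.170 M of coupling partner, whatever the solid charge. Dividing by the flask's charge, we expect 20.1%. We commit to no optimum.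

The forecast says 22%, higher than ours, and 40% at 2.5 equiv. Its ground: “once the solid is saturating, the rate barely depends on how much is charged”.

The flask gives 18.5%, and 24.3% at 2.57 equiv.

    starting material + coupling partner → single product (k = 0.140 L mol⁻¹ min⁻¹)
    starting material + coupling partner → other mono adduct (k = 0.00840 L mol⁻¹ min⁻¹)
    coupling partner + single product → bis adduct (k = 0.0400 L mol⁻¹ min⁻¹)
    coupling partner + other mono adduct → bis adduct (k = 0.400 L mol⁻¹ min⁻¹)
    single product ⇌ isomer of the product (K = 5.70, k = 0.00320 min⁻¹)
    solid substrate ⇌ starting material, rate k6*(cs6 - [starting material]) while solid is left; crystals form when [starting material] > cs6 (solubility = 0.0630 M, k = 0.0270 min⁻¹)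

The flask's 18.5% is an output of 0.0314 M, below our 0.0341 M, and 53.0% of its charge is still solid at 80.0 min. A neighbour flask keeps the coupling partner and the time but holds 0.68 M of solid substrate. Our output divided by that charge gives 5.01%. The neighbour ends with 88.3% of its charge still solid and 4.62% of single product.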